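**Retrosynthetic overview**

- The route rests on ring A: its O6 and O7 phenols are free and nucleophilic, whereas the 5-OH is held in a hydrogen bond to the C4 carbonyl. The vicinal O6/O7 bis(hydrogen sulfate) can therefore be installed last, with the ring B 3',4'-catechol masked as a dipivalate.
- 13 ⇒ 12 by methanolysis of two aryl pivalates; 12 ⇒ triol 9 + 2 Me3N·SO3 (two O–S bonds, no ring closed).
- 9 ⇒ 8 by BBr3 O-demethylation; 8 ⇒ 6 + pivaloyl chloride; 6 ⇒ 5 by benzyl hydrogenolysis.
- 5 ⇒ chalcone 3 by I2/DMSO oxidative cyclisation; 3 ⇒ 1 + 2 by Claisen–Schmidt condensation.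
- Ring order: rings A and B are bought as the arenes 1 and 2; ring C (the pyranone) is the only ring closed, in step 2.

Key step: step 6

Assumption: the hydrogen sulfate esters 11, 12 and 13 are drawn as free acids, as in the target. In solution they are handled as trialkylammonium or potassium salts, and the acid form of 13 is liberated only in the final cold acidification.

**Step 1**
Reactants: 1 6-hydroxy-2,3,4-trimethoxyacetophenone; 2 3,4-bis(benzyloxy)benzaldehyde
Product: 3 (E)-1-(6-hydroxy-2,3,4-trimethoxyphenyl)-3-[3,4-bis(benzyloxy)phenyl]prop-2-en-1-one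
Conditions: KOH (50% aq), EtOH, rt; then 1 M HCl
Reagents that add atoms: none
Why: Claisen–Schmidt aldol condensation of the methyl ketone with a non-enolisable aldehyde, in which E1cB dehydration should give the conjugated E-enone as the thermodynamic isomer and the methyl and benzyl ethers are inert to hydroxide.

**Step 2**
Reactants: 3 (E)-1-(6-hydroxy-2,3,4-trimethoxyphenyl)-3-[3,4-bis(benzyloxy)phenyl]prop-2-en-1-one
Product: 5 3',4'-bis(benzyloxy)-5,6,7-trimethoxyflavone, via racemic flavanone 4 (not isolated)
Conditions: I2 (10 mol %), DMSO, 125 °C; aq Na2S2O3 wash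
Reagents that add atoms: none
Why: Oxidative cyclisation of a 2'-hydroxychalcone, in which oxa-Michael closure of ring C gives the flavanone, α-iodination and loss of HI give the flavone, and DMSO reoxidises HI; the C2 stereocentre of 4 is transient and is erased, and aryl benzyl ethers should tolerate catalytic iodine.

**Step 3**
Reactants: 5 3',4'-bis(benzyloxy)-5,6,7-trimethoxyflavone
Product: 6 3',4'-dihydroxy-5,6,7-trimethoxyflavone
Conditions: H2 (1 atm), 10% Pd/C, THF/MeOH, rt
Reagents that add atoms: none
Why: Catalytic hydrogenolysis of the two benzylic C–O bonds, with the flavone C2=C3 bond (a doubly aryl-conjugated vinylogous ester) and the methyl ethers expected to survive at 1 atm and room temperature.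

**Step 4**
Reactants: 6 3',4'-dihydroxy-5,6,7-trimethoxyflavone; 7 pivaloyl chloride
Product: 8 5,6,7-trimethoxy-3',4'-bis(pivaloyloxy)flavone
Conditions: PivCl (2.5 equiv), pyridine, DMAP (cat.), CH2Cl2, 0 °C → rt
Reagents that add atoms: pivaloyl chloride (7), CC(C)(C)C(=O)Cl
Why: DMAP-catalysed O-acylation of the only two free phenols, giving hindered aryl esters chosen to withstand the Lewis acid of the next step and to leave under mild base at the end.

**Step 5**
Reactants: 8 5,6,7-trimethoxy-3',4'-bis(pivaloyloxy)flavone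
Product: 9 3',4'-di-O-pivaloyl-6-hydroxyluteolin (5,6,7-trihydroxy-3',4'-bis(pivaloyloxy)flavone)
Conditions: BBr3 (8 equiv, 1 M in CH2Cl2), CH2Cl2, −78 °C → rt; ice-water work-up
Reagents that add atoms: none
Why: Lewis acid O-demethylation of aryl methyl ethers, in which boron coordinates each ether oxygen and bromide attacks the methyl carbon (the carbonyl-chelated 5-OMe first, then 6- and 7-OMe), while the hindered pivaloyl carbonyls should resist acyl–oxygen cleavage at or below room temperature and the alcohol-free work-up avoids HBr-driven transesterification.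

**Step 6**
Reactants: 9 3',4'-di-O-pivaloyl-6-hydroxyluteolin; 10 sulfur trioxide trimethylamine complex
Product: 12 3',4'-di-O-pivaloyl-6-hydroxyluteolin 6,7-bis(hydrogen sulfate), via 7-monosulfate 11 (not isolated)
Conditions: Me3N·SO3 (8 equiv), Et3N (10 equiv), DMF, 55 °C, Ar; Sephadex LH-20
Reagents that add atoms: sulfur trioxide trimethylamine complex (10), C[N+](C)(C)S(=O)(=O)[O-]
Why: Triethylamine converts the acidic ring A phenols into phenoxides, and the O7 phenoxide (a vinylogous carboxylate para to the C4 carbonyl, the most acidic site) attacks the sulfur of Me3N–SO3 and expels trimethylamine to give monosulfate 11; the O6 phenoxide then repeats this sulfuryl transfer, more slowly because it sits beside a sulfate anion, which is why excess reagent and warming are used. The closest known reaction type is the O-sulfation of flavonoid phenols with sulfur trioxide–amine complexes. No ring is closed and no stereocentre is formed; the step makes only the two O–S bonds. The selectivity needed is O6 and O7 over O5 and over ring B: the 5-OH is held in a six-membered hydrogen bond to the C4 carbonyl and is flanked by C4a and the O6 substituent, so it should stay free below about 60 °C, and the ring B oxygens are blocked as pivalates, which are not solvolysed in aprotic DMF with a tertiary amine. Argon is used because the deprotonated 5,6,7-triol is sensitive to air oxidation.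

**Step 7**
Reactants: 12 3',4'-di-O-pivaloyl-6-hydroxyluteolin 6,7-bis(hydrogen sulfate)
Product: 13 6-hydroxyluteolin 6,7-disulfate
Conditions: K2CO3 (4 equiv), degassed MeOH, Ar, 0 °C → rt; then 1 M HCl to pH 2 at 0 °C, C18 desalting, freeze-drying
Reagents that add atoms: none
Why: Base-mediated transesterification (methanolysis) of the two aryl pivalates should release the catechol and methyl pivalate, while aryl sulfate monoester anions are inert to carbonate and methoxide, and a brief cold acidification gives the acid form without hydrolysing the sulfates.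

**Compound list**

1 | 6-hydroxy-2,3,4-trimethoxyacetophenone | CC(=O)c1c(O)cc(OC)c(OC)c1OC | starting material
2 | 3,4-bis(benzyloxy)benzaldehyde | O=Cc1ccc(OCc2ccccc2)c(OCc2ccccc2)c1 | starting material
3 | (E)-1-(6-hydroxy-2,3,4-trimethoxyphenyl)-3-[3,4-bis(benzyloxy)phenyl]prop-2-en-1-one | O=C(/C=C/c1ccc(OCc2ccccc2)c(OCc2ccccc2)c1)c1c(O)cc(OC)c(OC)c1OC | intermediate
4 | racemic 3',4'-bis(benzyloxy)-5,6,7-trimethoxyflavanone | O=C1CC(c2ccc(OCc3ccccc3)c(OCc3ccccc3)c2)Oc2cc(OC)c(OC)c(OC)c12 | intermediate
5 | 3',4'-bis(benzyloxy)-5,6,7-trimethoxyflavone | O=c1cc(-c2ccc(OCc3ccccc3)c(OCc3ccccc3)c2)oc2cc(OC)c(OC)c(OC)c12 | intermediate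
6 | 3',4'-dihydroxy-5,6,7-trimethoxyflavone | O=c1cc(-c2ccc(O)c(O)c2)oc2cc(OC)c(OC)c(OC)c12 | intermediate
7 | pivaloyl chloride | CC(C)(C)C(=O)Cl | starting material
8 | 5,6,7-trimethoxy-3',4'-bis(pivaloyloxy)flavone | O=c1cc(-c2ccc(OC(=O)C(C)(C)C)c(OC(=O)C(C)(C)C)c2)oc2cc(OC)c(OC)c(OC)c12 | intermediate
9 | 3',4'-di-O-pivaloyl-6-hydroxyluteolin | O=c1cc(-c2ccc(OC(=O)C(C)(C)C)c(OC(=O)C(C)(C)C)c2)oc2cc(O)c(O)c(O)c12 | intermediate
10 | sulfur trioxide trimethylamine complex | C[N+](C)(C)S(=O)(=O)[O-] | starting material
11 | 3',4'-di-O-pivaloyl-6-hydroxyluteolin 7-(hydrogen sulfate) | O=c1cc(-c2ccc(OC(=O)C(C)(C)C)c(OC(=O)C(C)(C)C)c2)oc2cc(OS(=O)(=O)O)c(O)c(O)c12 | intermediate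
12 | 3',4'-di-O-pivaloyl-6-hydroxyluteolin 6,7-bis(hydrogen sulfate) | O=c1cc(-c2ccc(OC(=O)C(C)(C)C)c(OC(=O)C(C)(C)C)c2)oc2cc(OS(=O)(=O)O)c(OS(=O)(=O)O)c(O)c12 | intermediate
13 | 6-hydroxyluteolin 6,7-disulfate | O=c1cc(-c2ccc(O)c(O)c2)oc2cc(OS(=O)(=O)O)c(OS(=O)(=O)O)c(O)c12 | target

**Step count**

Total steps: 7. Longest linear sequence: 7 steps (1 → 3 → 5 → 6 → 8 → 9 → 12 → 13).

**Steps most likely to fail**

Step 6 (bis-sulfation). The second sulfuryl transfer, at O6 beside the O7 sulfate anion, may stall, and forcing it may bring in O5; the charged mono-, di- and tri-sulfates are also hard to separate. The fallback sets out from 9 and uses protected sulfate diesters instead of an SO3 complex. Treatment of 9 with 2,2,2-trichloroethyl chlorosulfate (Et3N, DMAP, THF, 0 °C → rt) should give 3',4'-di-O-pivaloyl-6-hydroxyluteolin 6,7-bis(2,2,2-trichloroethyl sulfate) F1, a neutral compound that can be purified on silica and freed of regioisomers. Zn dust and HCO2NH4 in MeOH at rt should then remove both trichloroethyl groups by reductive fragmentation without touching the pivalates, and the route is rejoined at 12.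

Step 5 (BBr3 demethylation). The slow cleavage of the 7-O-methyl ether needs excess BBr3 at room temperature, and partial acyl–oxygen cleavage of the pivalates may occur over that time. The fallback sets out from 6 and exchanges the ring B esters for sulfonates, which are inert to BBr3, then changes the ring A ethers to hydrogenolysable ones.
- TsCl, Et3N and DMAP in CH2Cl2 should give 5,6,7-trimethoxy-3',4'-bis(tosyloxy)flavone F2.
- BBr3 in CH2Cl2 (−78 °C → rt) should give 5,6,7-trihydroxy-3',4'-bis(tosyloxy)flavone F3.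
- BnBr (2.2 equiv) and K2CO3 in DMF at rt should alkylate O6 and O7 but not the chelated 5-OH, giving 6,7-bis(benzyloxy)-5-hydroxy-3',4'-bis(tosyloxy)flavone F4.
- KOH in MeOH/THF at 50 °C should cleave the aryl tosylates to 6,7-bis(benzyloxy)-5,3',4'-trihydroxyflavone F5.
- PivCl (2.2 equiv) in pyridine at 0 °C should acylate only ring B, giving 6,7-bis(benzyloxy)-5-hydroxy-3',4'-bis(pivaloyloxy)flavone F6.
- H2 over 10% Pd/C in THF/MeOH should remove the benzyl ethers, and the route is rejoined at 9.

Step 7 (depivaloylation and acid-form isolation). In basic methanol the freed ring B catecholate may be oxidised by air and the second, hindered pivalate may leave slowly; the sulfates may also hydrolyse if acidification is prolonged. The fallback sets out from 12 and replaces chemical methanolysis by biocatalytic hydrolysis at neutral pH. Porcine liver esterase in potassium phosphate buffer (pH 7, 5% DMSO, 30 °C, Ar) should cleave both pivalates, as esterases do with catechol dipivalate prodrugs, and the same cold acidification and C18 desalting return the route at 13. No new compound is made on this path.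

**Further compounds**

F1 | step 6 | 3',4'-di-O-pivaloyl-6-hydroxyluteolin 6,7-bis(2,2,2-trichloroethyl sulfate) | O=c1cc(-c2ccc(OC(=O)C(C)(C)C)c(OC(=O)C(C)(C)C)c2)oc2cc(OS(=O)(=O)OCC(Cl)(Cl)Cl)c(OS(=O)(=O)OCC(Cl)(Cl)Cl)c(O)c12
F2 | step 5 | 5,6,7-trimethoxy-3',4'-bis(tosyloxy)flavone | O=c1cc(-c2ccc(OS(=O)(=O)c3ccc(C)cc3)c(OS(=O)(=O)c3ccc(C)cc3)c2)oc2cc(OC)c(OC)c(OC)c12
F3 | step 5 | 5,6,7-trihydroxy-3',4'-bis(tosyloxy)flavone | O=c1cc(-c2ccc(OS(=O)(=O)c3ccc(C)cc3)c(OS(=O)(=O)c3ccc(C)cc3)c2)oc2cc(O)c(O)c(O)c12
F4 | step 5 | 6,7-bis(benzyloxy)-5-hydroxy-3',4'-bis(tosyloxy)flavone | O=c1cc(-c2ccc(OS(=O)(=O)c3ccc(C)cc3)c(OS(=O)(=O)c3ccc(C)cc3)c2)oc2cc(OCc3ccccc3)c(OCc3ccccc3)c(O)c12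
F5 | step 5 | 6,7-bis(benzyloxy)-5,3',4'-trihydroxyflavone | O=c1cc(-c2ccc(O)c(O)c2)oc2cc(OCc3ccccc3)c(OCc3ccccc3)c(O)c12
F6 | step 5 | 6,7-bis(benzyloxy)-5-hydroxy-3',4'-bis(pivaloyloxy)flavone | O=c1cc(-c2ccc(OC(=O)C(C)(C)C)c(OC(=O)C(C)(C)C)c2)oc2cc(OCc3ccccc3)c(OCc3ccccc3)c(O)c12
F0 | step 7 | none | none
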